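The runs were generated by integration on assumed constants.

5.00 d was the number I carried through this series: the time in which the gap between the target and its plateau halves, my plateau half-life, read from the amber run.

| flask | starting material | protic impurity | remark | time |
|---|---|---|---|---|
| grey | 0.012 M | 2 mM | run made earlier |  |
| blue | 0.027 M | 2 mM | run made earlier |  |
| amber | 0.074 M | 2 mM | run made earlier |  |
| dusk | 0.010 M | 2.00 mM |  | 20 d |
| winter | 0.020 M | 2.00 mM |  | 20 d |
| dawn | 0.040 M | 2.00 mM |  | 20 d |
| autumn | 0.080 M | 2.00 mM |  | 20 d |

- grey (time / d: target / %): 0.833: 11; 2.50: 27; 5.00: 45; 8.00: 59; 10.0: 62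
- blue (time / d: target / %): 2.08: 25; 4.00: 41; 6.00: 49; 8.00: 60; 10.0: 66
- amber (time / d: target / %): 0.833: 12; 2.50: 29; 5.00: 46; 8.00: 61; 10.0: 69

(each reading ± 1.5 percentage points)

- the numbers in the tables scatter with a standard deviation of 1.5 percentage points
- a reading or a percentage of target counts all its forms, free or not
- "hardly changes" means that all values lie within two and a half points (for a concentration: within two and a half percent of the largest)

- amount of target at the end, in percent of the starting material charged for dusk, winter, dawn, autumn, in this order
- the course of these numbers from the first flask to the last (hardly changes / falls, then rises / falls all the way / rises, then falls / rises all the way)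

In the amber run the target stood at 46% at 5.00 d and at 69% at 10.0 d, so the second equal interval gained half of what the first had gained, and that gives the half-life. I distrusted a constant taken from two readings, so I took the plateau they imply, 92.0%, and predicted a third amber reading: 61.7% at 8.00 d, where 61% was read. The curve held, and counting half-lives then gave a rule: 2.00 half-lives lie in each 10.0 d, so the reading at 10.0 d times 1.25 gives the target at 20 d.

The honest objection came from the grey run, whose own pair of readings gives a shorter half-life, 3.56 d, and so 70.8% at 20 d. But that rests on one late reading: grey gained 3 percentage points over its last interval where amber gained 8 points, and with a scatter of 1.5 points per reading I did not trust that gap. Up to 8.00 d the grey and amber curves differ by 2 points or less, so I kept one half-life for the series. The rule then gave 77.5% for grey, 82.5% for blue and 86.2% for amber. I therefore expected dusk just under the grey figure, autumn just over the amber figure, and a steady rise between them.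

The forecast gave 70%, 79%, 84% and 86%, rises all the way, on the view of “a fixed 2 mM of impurity removing a fixed amount of material”, and its dusk value stood lower than my grey figure.

The flasks gave 76.8%, 80.1%, 83.2% and 85.3% at 20 d, so the row rises all the way.

    starting material ⇌ intermediate A (K = 1.50, k = 3.70 × 10⁻⁵ s⁻¹)
    starting material → intermediate B (k = 4.30 × 10⁻⁶ s⁻¹)
    intermediate B → side product (k = 7.50 × 10⁻⁶ s⁻¹)
    intermediate B → target (k = 9.60 × 10⁻⁵ s⁻¹)
    intermediate B ⇌ intermediate C (K = 0.500, k = 2.00 × 10⁻⁶ s⁻¹)
    crystals ⇌ target, rate k6*(cs6 - [target]) while solid is left; crystals form when [target] > cs6 (solubility = 8.70 mM, k = 9.30 × 10⁻⁵ s⁻¹)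
    starting material + protic impurity → quenched substrate (k = 5.50 × 10⁻⁴ M⁻¹ s⁻¹)

The rise from dusk to autumn, 8.4 points, has the step from starting material + protic impurity to quenched substrate as its largest single effect: without that step the rise is 0 points, and at 20.0 d quenched substrate stood higher in dusk, at 13.1% of the charge, than in autumn, at 2.50%. Counted on starting material and intermediate A together, my 2.00 half-lives called for a fall by a factor of 4.00 from 10.0 d to 20.0 d, and in autumn that pair went from 22.4% to 5.39%, a fall by a factor of 4.16.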